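In a one-step world free monomer simply decays with one lifetime τ, so a flask of duration t is worth t/τ lifetimes and converts a fraction 1 − exp(−t/τ). You asked me for a quick number on these flasks, and your hunch was the forecast below.

| flask | free monomer | transfer agent | capture agent | initiator | temperature | remark | time |
|---|---|---|---|---|---|---|---|
| Monday's | 0.25 M | 5 mM | 0.0125 M | 1.2 mM | −20 °C | run made earlier |  |
| Tuesday's | 0.25 M | 11 mM | 0.0125 M | 1.2 mM | 10 °C | run made earlier |  |
| Friday's | 0.25 M | 7.5 mM | 0.025 M | 1.2 mM | −20 °C | run made earlier |  |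
| blue | 0.25 M | 7.50 mM | 0.0125 M | 1.2 mM | 10 °C |  | 4.0 h |
| ochre | 0.25 M | 7.50 mM | 0.0125 M | 1.2 mM | 35 °C |  | 4.0 h |
| violet | 0.25 M | 7.50 mM | 0.0125 M | 1.2 mM |  | at −15 °C until 80 min, from then on at 35 °C | 4.0 h |
| amber | 0.25 M | 7.50 mM | 0.0125 M | 1.2 mM | −15 °C |  | 4.0 h |

- Monday's (time / h: monomer in chains / %): 0.833: 0; 1.33: 0; 3.00: 0; 6.00: 0.4; 12.0: 1.0
- Tuesday's (time / h: monomer in chains / %): 0.500: 0.7; 1.00: 1.7; 1.33: 2.1; 2.00: 6.0; 2.50: 8.8
- Friday's (time / h: monomer in chains / %): 0.833: 0; 1.33: 0.9; 3.00: 0.5; 6.00: 0.2; 12.0: 0.9

(standard deviation of a reading: 0.5 percentage points)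

- a reading or a percentage of monomer in chains counts all its forms, free or not

- the best flask by amount of monomer in chains, in percent of the free monomer charged; "all alike" if 1.5 percentage points covers them all (blue / ochre / violet / amber / all alike)
- amount of monomer in chains at the end, in percent of the free monomer charged, blue
- amount of monomer in chains at the end, in percent of the free monomer charged, ochre
- amount of monomer in chains at the end, in percent of the free monomer charged, violet
- amount of monomer in chains at the end, in percent of the free monomer charged, amber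

I counted lifetimes. Tuesday's late readings rose by 6.7 percentage points, well above the scatter of 0.5 points. I took free monomer to be what was not in chains, and from that remainder at 1.33 h and at 2.50 h I read the monomer lifetime, the pseudo-first-order time in which free monomer falls by a factor e, as τ = 16.5 h at 10 °C. It is a reading and carries that scatter, and I set aside that Tuesday's flask held 11 mM of transfer agent against 7.50 mM here.

With rates doubled every 10 degrees, going from 10 °C to 35 °C gave a factor 5.66, so τ became 2.92 h. Ochre's 4.0 h was then 1.37 lifetimes, and I committed to 74.6%. I counted violet's cold start as nothing, which left 2.67 h hot, or 0.914 lifetimes and 59.9%.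

The forecast named ochre as best. It gave blue 14% (9% to 20%), ochre 60% (25% to 85%), violet 47% (18% to 72%) and amber 0.3% (0% to 1.5%), adding of ochre that “an unseen ceiling or initiator burnout could lower it”. My ochre stood higher than the forecast's, and so did my violet.

The best flask was ochre: ochre gave 73.3%, violet 67.0%, blue 15.6% and amber 0.282%. Left to 40.0 h, ochre reached 79.9%. My hot τ counts 13.7 lifetimes for that time, but 79.9% is worth 1.60 lifetimes, so my ochre figure lay 1.3 points from the flask at 4.0 h, and the count had parted from the flask by 40.0 h.

    free monomer + initiator → living end + monomer in chains (k = 0.00260 M⁻¹ s⁻¹, Ea = 78.0 kJ mol⁻¹)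
    free monomer + living end → monomer in chains + living end, rate k2*[living end]*[free monomer] (k = 0.280 M⁻¹ s⁻¹, Ea = 40.0 kJ mol⁻¹)
    living end + transfer agent → dead chain (kL = 0.00890 M⁻¹ s⁻¹, Ea = 77.0 kJ mol⁻¹)
    free monomer → decomposition product (k = 1.20 × 10⁻⁸ s⁻¹, Ea = 111 kJ mol⁻¹)
    initiator + monomer in chains ⇌ idle complex, settled at all times (K = 10.0 M⁻¹, ΔH = −83.0 kJ mol⁻¹)
    living end + capture agent → trapped intermediate (k = 0.0120 M⁻¹ s⁻¹, Ea = 74.0 kJ mol⁻¹)
    (constants at 35 °C)

The neighbour with ochre's charge at 20 °C sits, by my rule, one doubling above Tuesday's temperature, so my τ is 8.25 h, and 4.0 h is 0.485 lifetimes, or 38.4%. The computed flask gave 44.1%.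

(The data are simulated with constants of no real substance; noise was put on by code.)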